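**Retrosynthetic overview**
- Target ⇐ BCl3 debenzylation ⇐ Pd-catalysed hydroxylation of C4–Br ⇐ Heck styrylation of C6–Br of a trans-4,6-dibromo-2,3-diaryl-2,3-dihydrobenzofuran.
- Dihydrofuran ring (the only ring made; every benzene ring is bought) ⇐ acid closure of a phenol onto a p-alkoxybenzylic carbinol, which places C2 trans to C3 ⇐ aryl Grignard + lactol ⇐ ozonolysis of a propenyl group.
- C3–C3a bond and the C3 configuration ⇐ aromatic Claisen rearrangement of an (R,E)-1-methyl-3-arylallyl 3,5-dibromophenyl ether (symmetrical arene, so one regioisomer; 1,3-chirality transfer).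
- That ether ⇐ Mitsunobu inversion of ethyl (S)-lactate with 3,5-dibromophenol, then one-pot iBu2AlH reduction/Horner–Wadsworth–Emmons olefination; the lactate carbon later leaves as acetaldehyde.
- Ring order: transient lactol in step 5, dihydrofuran ring closed in step 7; the two bromines then become the styryl group and the 4-hydroxyl.

Assumption: 1, 2, 4, 13 and 17 are catalogue compounds; the target SMILES is read as the trans (2R,3R) isomer.

**Step 1**
Reactants: 1 3,5-dibromophenol; 2 ethyl (S)-lactate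
Product: 3 ethyl (2R)-2-(3,5-dibromophenoxy)propanoate
Conditions: PPh3, DIAD, THF, 0 °C → rt
Reagents that add atoms: none
Why: Mitsunobu etherification in which the acidic phenol displaces the activated secondary hydroxyl by SN2 with clean inversion, turning the bought (S) centre into the (R)-aryloxy ester.

**Step 2**
Reactants: 4 1,3-bis(benzyloxy)-5-(bromomethyl)benzene
Product: 5 diethyl {[3,5-bis(benzyloxy)phenyl]methyl}phosphonate
Conditions: P(OEt)3 (neat), 140 °C
Reagents that add atoms: triethyl phosphite, CCOP(OCC)OCC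
Why: Michaelis–Arbuzov reaction of a reactive benzylic bromide; no stereocentre is involved.

**Step 3**
Reactants: 3 ethyl (2R)-2-(3,5-dibromophenoxy)propanoate; 5 diethyl {[3,5-bis(benzyloxy)phenyl]methyl}phosphonate
Product: 7 1,3-dibromo-5-{[(2R,3E)-4-[3,5-bis(benzyloxy)phenyl]but-3-en-2-yl]oxy}benzene, via aldehyde 6 (not isolated)
Conditions: iBu2AlH (1.05 equiv), CH2Cl2, −78 °C; then 5/KN(SiMe3)2 (premixed, THF, −78 °C), −78 °C → rt
Reagents that add atoms: none
Why: The low-temperature reduction stops at the aluminium hemiacetal, which releases the epimerisable α-aryloxy aldehyde only in the presence of the phosphonate anion, so it is trapped at once in an E-selective Horner–Wadsworth–Emmons olefination that leaves the stereocentre untouched.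

**Step 4**
Reactants: 7 1,3-dibromo-5-{[(2R,3E)-4-[3,5-bis(benzyloxy)phenyl]but-3-en-2-yl]oxy}benzene
Product: 9 2-{(1R,2E)-1-[3,5-bis(benzyloxy)phenyl]but-2-en-1-yl}-3,5-dibromophenol, via ortho-dienone 8 (not isolated)
Conditions: PhNEt2 (degassed), 185 °C, sealed tube
Reagents that add atoms: none
Why: Aromatic Claisen rearrangement ([3,3]-sigmatropic) to either of the two equivalent ortho positions, through a chair transition state with the carbinol methyl equatorial, so the lactate-derived configuration is transferred suprafacially to the new benzylic carbon (R) with an E-propenyl group before dienone 8 tautomerises to the phenol.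

**Step 5**
Reactants: 9 2-{(1R,2E)-1-[3,5-bis(benzyloxy)phenyl]but-2-en-1-yl}-3,5-dibromophenol
Product: 12 (3R)-3-[3,5-bis(benzyloxy)phenyl]-4,6-dibromo-2,3-dihydro-1-benzofuran-2-ol (C2 anomer mixture), via ozonide 10 (not isolated), via hydroxy aldehyde 11 (not isolated)
Conditions: O3, CH2Cl2, −78 °C (Sudan Red 7B endpoint); then PPh3, −78 °C → rt; used crude
Reagents that add atoms: ozone, [O-][O+]=O
Why: Ozonolysis with reductive work-up cleaves the only C=C bond and expels the lactate carbon as acetaldehyde, and the aldehyde is captured by the ortho phenol as a lactol under neutral cold conditions that avoid enolisation at C3 and dehydration to the benzofuran.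

**Step 6**
Reactants: 12 (3R)-3-[3,5-bis(benzyloxy)phenyl]-4,6-dibromo-2,3-dihydro-1-benzofuran-2-ol; 13 1-(benzyloxy)-4-bromo-2-methoxybenzene
Product: 15 2-{(1R)-1-[3,5-bis(benzyloxy)phenyl]-2-[4-(benzyloxy)-3-methoxyphenyl]-2-hydroxyethyl}-3,5-dibromophenol (carbinol epimer mixture), via aryl Grignard reagent 14 (not isolated)
Conditions: 13, Mg, THF, rt (3 equiv of 14); add 12, THF, −78 → 0 °C; aq. NH4Cl
Reagents that add atoms: none
Why: Grignard addition to the ring-opened magnesium phenoxide–aldehyde form of the lactol is faster than enolisation at low temperature (the ortho phenoxide also lowers the acidity of the C3–H), so C3 is retained and the new carbinol centre forms as an inconsequential epimer mixture.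

**Step 7**
Reactants: 15 2-{(1R)-1-[3,5-bis(benzyloxy)phenyl]-2-[4-(benzyloxy)-3-methoxyphenyl]-2-hydroxyethyl}-3,5-dibromophenol
Product: 16 (2R,3R)-2-[4-(benzyloxy)-3-methoxyphenyl]-3-[3,5-bis(benzyloxy)phenyl]-4,6-dibromo-2,3-dihydro-1-benzofuran
Conditions: TsOH·H2O (10 mol%), CH2Cl2 (0.02 M), 0 °C → rt
Reagents that add atoms: none
Why: Acid ionises the p-alkoxybenzylic alcohol and the neighbouring phenol oxygen captures the cation (intramolecular SN1 etherification) anti to the C3 aryl group, and because the closure is reversible both carbinol epimers converge on the thermodynamically favoured trans (2R,3R) ring.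

**Step 8**
Reactants: 16 (2R,3R)-2-[4-(benzyloxy)-3-methoxyphenyl]-3-[3,5-bis(benzyloxy)phenyl]-4,6-dibromo-2,3-dihydro-1-benzofuran; 17 4-ethenyl-2-methoxyphenyl acetate
Product: 18 4-[(E)-2-{(2R,3R)-2-[4-(benzyloxy)-3-methoxyphenyl]-3-[3,5-bis(benzyloxy)phenyl]-4-bromo-2,3-dihydro-1-benzofuran-6-yl}ethenyl]-2-methoxyphenyl acetate
Conditions: Pd(OAc)2 (5 mol%), P(o-tol)3 (10 mol%), Et3N, DMF, 90 °C; 1.05 equiv of 17
Reagents that add atoms: none
Why: Mizoroki–Heck reaction in which oxidative addition is faster at the unhindered C6–Br than at C4–Br (flanked by the ring fusion and the C3 aryl group), and syn insertion/β-hydride elimination gives the E-stilbene without touching C2 or C3.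

**Step 9**
Reactants: 18 4-[(E)-2-{(2R,3R)-2-[4-(benzyloxy)-3-methoxyphenyl]-3-[3,5-bis(benzyloxy)phenyl]-4-bromo-2,3-dihydro-1-benzofuran-6-yl}ethenyl]-2-methoxyphenyl acetate
Product: 19 (2R,3R)-2-[4-(benzyloxy)-3-methoxyphenyl]-3-[3,5-bis(benzyloxy)phenyl]-6-[(E)-2-(4-hydroxy-3-methoxyphenyl)ethenyl]-2,3-dihydro-1-benzofuran-4-ol
Conditions: Pd2(dba)3 (2.5 mol%), tBuXPhos (10 mol%), KOH (5 equiv), 1,4-dioxane/H2O, 100 °C; then 1 M HCl
Reagents that add atoms: potassium hydroxide, [K+].[OH-]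
Why: Palladium-catalysed hydroxylation of the aryl bromide (C–O cross-coupling with hydroxide, using a bulky biarylphosphine that tolerates the ortho substituent), while the same hydroxide saponifies the aryl acetate and neither stereocentre is acidic enough to epimerise.

**Step 10**
Reactants: 19 (2R,3R)-2-[4-(benzyloxy)-3-methoxyphenyl]-3-[3,5-bis(benzyloxy)phenyl]-6-[(E)-2-(4-hydroxy-3-methoxyphenyl)ethenyl]-2,3-dihydro-1-benzofuran-4-ol
Product: 20 5-[(2R,3R)-4-hydroxy-2-(4-hydroxy-3-methoxyphenyl)-6-[(E)-2-(4-hydroxy-3-methoxyphenyl)ethenyl]-2,3-dihydro-1-benzofuran-3-yl]benzene-1,3-diol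
Conditions: BCl3 (8 equiv), C6HMe5 (10 equiv), CH2Cl2, −78 °C, 1 h; H2O quench at −78 °C
Reagents that add atoms: none
Why: Lewis-acid debenzylation at −78 °C cleaves the three aryl benzyl ethers but not the aryl methyl ethers, pentamethylbenzene traps the benzyl cations so that the stilbene and the electron-rich rings are not benzylated, and any reversible C2–O ionisation returns the same trans isomer.

**Compound list**
1 | 3,5-dibromophenol | Oc1cc(Br)cc(Br)c1 | starting material
2 | ethyl (S)-lactate | C[C@H](O)C(=O)OCC | starting material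
3 | ethyl (2R)-2-(3,5-dibromophenoxy)propanoate | C[C@@H](Oc1cc(Br)cc(Br)c1)C(=O)OCC | intermediate
4 | 1,3-bis(benzyloxy)-5-(bromomethyl)benzene | BrCc1cc(OCc2ccccc2)cc(OCc2ccccc2)c1 | starting material
5 | diethyl {[3,5-bis(benzyloxy)phenyl]methyl}phosphonate | CCOP(=O)(Cc1cc(OCc2ccccc2)cc(OCc2ccccc2)c1)OCC | intermediate
6 | (2R)-2-(3,5-dibromophenoxy)propanal | C[C@@H](Oc1cc(Br)cc(Br)c1)C=O | intermediate
7 | 1,3-dibromo-5-{[(2R,3E)-4-[3,5-bis(benzyloxy)phenyl]but-3-en-2-yl]oxy}benzene | C[C@@H](Oc1cc(Br)cc(Br)c1)/C=C/c1cc(OCc2ccccc2)cc(OCc2ccccc2)c1 | intermediate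
8 | (6R)-6-{(1S,2E)-1-[3,5-bis(benzyloxy)phenyl]but-2-en-1-yl}-3,5-dibromocyclohexa-2,4-dien-1-one | O=C1C=C(Br)C=C(Br)[C@@H]1[C@H](/C=C/C)c1cc(OCc2ccccc2)cc(OCc2ccccc2)c1 | intermediate
9 | 2-{(1R,2E)-1-[3,5-bis(benzyloxy)phenyl]but-2-en-1-yl}-3,5-dibromophenol | Oc1cc(Br)cc(Br)c1[C@H](/C=C/C)c1cc(OCc2ccccc2)cc(OCc2ccccc2)c1 | intermediate
10 | 3-{(R)-[3,5-bis(benzyloxy)phenyl](2,4-dibromo-6-hydroxyphenyl)methyl}-5-methyl-1,2,4-trioxolane (mixture at the two ring carbons) | CC1OOC(O1)[C@H](c1cc(OCc2ccccc2)cc(OCc2ccccc2)c1)c1c(O)cc(Br)cc1Br | intermediate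
11 | (2R)-2-[3,5-bis(benzyloxy)phenyl]-2-(2,4-dibromo-6-hydroxyphenyl)acetaldehyde | O=C[C@H](c1cc(OCc2ccccc2)cc(OCc2ccccc2)c1)c1c(O)cc(Br)cc1Br | intermediate
12 | (3R)-3-[3,5-bis(benzyloxy)phenyl]-4,6-dibromo-2,3-dihydro-1-benzofuran-2-ol (C2 anomer mixture) | OC1Oc2cc(Br)cc(Br)c2[C@H]1c1cc(OCc2ccccc2)cc(OCc2ccccc2)c1 | intermediate
13 | 1-(benzyloxy)-4-bromo-2-methoxybenzene | COc1cc(Br)ccc1OCc1ccccc1 | starting material
14 | [4-(benzyloxy)-3-methoxyphenyl]magnesium bromide | COc1cc([Mg]Br)ccc1OCc1ccccc1 | intermediate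
15 | 2-{(1R)-1-[3,5-bis(benzyloxy)phenyl]-2-[4-(benzyloxy)-3-methoxyphenyl]-2-hydroxyethyl}-3,5-dibromophenol (carbinol epimer mixture) | OC(c1ccc(OCc2ccccc2)c(OC)c1)[C@H](c1cc(OCc2ccccc2)cc(OCc2ccccc2)c1)c1c(O)cc(Br)cc1Br | intermediate
16 | (2R,3R)-2-[4-(benzyloxy)-3-methoxyphenyl]-3-[3,5-bis(benzyloxy)phenyl]-4,6-dibromo-2,3-dihydro-1-benzofuran | Brc1cc(Br)c2c(c1)O[C@@H](c1ccc(OCc3ccccc3)c(OC)c1)[C@@H]2c1cc(OCc2ccccc2)cc(OCc2ccccc2)c1 | intermediate
17 | 4-ethenyl-2-methoxyphenyl acetate | C=Cc1ccc(OC(C)=O)c(OC)c1 | starting material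
18 | 4-[(E)-2-{(2R,3R)-2-[4-(benzyloxy)-3-methoxyphenyl]-3-[3,5-bis(benzyloxy)phenyl]-4-bromo-2,3-dihydro-1-benzofuran-6-yl}ethenyl]-2-methoxyphenyl acetate | CC(=O)Oc1ccc(/C=C/c2cc(Br)c3c(c2)O[C@@H](c2ccc(OCc4ccccc4)c(OC)c2)[C@@H]3c2cc(OCc3ccccc3)cc(OCc3ccccc3)c2)cc1OC | intermediate
19 | (2R,3R)-2-[4-(benzyloxy)-3-methoxyphenyl]-3-[3,5-bis(benzyloxy)phenyl]-6-[(E)-2-(4-hydroxy-3-methoxyphenyl)ethenyl]-2,3-dihydro-1-benzofuran-4-ol | COc1cc(/C=C/c2cc(O)c3c(c2)O[C@@H](c2ccc(OCc4ccccc4)c(OC)c2)[C@@H]3c2cc(OCc3ccccc3)cc(OCc3ccccc3)c2)ccc1O | intermediate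
20 | 5-[(2R,3R)-4-hydroxy-2-(4-hydroxy-3-methoxyphenyl)-6-[(E)-2-(4-hydroxy-3-methoxyphenyl)ethenyl]-2,3-dihydro-1-benzofuran-3-yl]benzene-1,3-diol | COc1cc(/C=C/c2cc(O)c3c(c2)O[C@@H](c2ccc(O)c(OC)c2)[C@@H]3c2cc(O)cc(O)c2)ccc1O | target

**Step count**
Total: 10 steps. Longest linear sequence: 9 steps (steps 1 and 3–10; step 2 is a one-step side branch).

**Three steps most likely to fail**

Step 6. The lactol is an α,α-diaryl aldehyde in disguise: the basic Grignard reagent can enolise it (loss of configuration at C3), and traces of acid dehydrate it to the achiral 3-arylbenzofuran. The fallback sets out from 12 and comes back at 15. It replaces the organomagnesium reagent by a non-basic, rhodium-catalysed 1,2-addition of commercial [4-(benzyloxy)-3-methoxyphenyl]boronic acid to the open aldehyde form ([Rh(cod)OH]2, 1,4-dioxane/H2O, 50 °C). No new compound is made (entry F0).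

Step 8. The two bromides are told apart only by steric hindrance, so coupling at C4 or double coupling can compete. The fallback sets out from 15 and comes back at 19, and it also bypasses step 9. Copper-catalysed intramolecular O-arylation of the benzylic alcohol of 15 (CuI, 1,10-phenanthroline, Cs2CO3, toluene, 110 °C) can reach only the ortho bromide and keeps the phenol as the future 4-hydroxyl. Because this coupling retains the carbinol configuration, it gives the C2-epimeric 6-bromo-2,3-dihydrobenzofuran-4-ol F1. TsOH·H2O in CH2Cl2 then equilibrates the mixture through reversible benzylic ionisation to the trans (2R,3R) isomer F2. Heck coupling of the single remaining bromide with 17 (Pd(OAc)2, P(o-tol)3, Et3N, DMF, 90 °C) gives the stilbene acetate F3, and K2CO3/MeOH removes the acetate to give 19.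

Step 9. Oxidative addition into the hindered C4–Br may be slow, and the phenoxides formed can compete with hydroxide and give diaryl ethers. The fallback sets out from 18 and comes back at 19. It splits the C–O bond formation in two: Miyaura borylation (Pd(dppf)Cl2, B2pin2, KOAc, 1,4-dioxane, 90 °C) gives the pinacol boronate F4, and NaBO3·4H2O in THF/H2O at rt then oxidises the C–B bond and cleaves the aryl acetate in the same flask.

**Further compounds**
F0 | step 6 | none | none
F1 | step 8 | (3R)-2-[4-(benzyloxy)-3-methoxyphenyl]-3-[3,5-bis(benzyloxy)phenyl]-6-bromo-2,3-dihydro-1-benzofuran-4-ol (C2 epimer mixture) | Brc1cc(O)c2c(c1)OC(c1ccc(OCc3ccccc3)c(OC)c1)[C@@H]2c1cc(OCc2ccccc2)cc(OCc2ccccc2)c1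
F2 | step 8 | (2R,3R)-2-[4-(benzyloxy)-3-methoxyphenyl]-3-[3,5-bis(benzyloxy)phenyl]-6-bromo-2,3-dihydro-1-benzofuran-4-ol | Brc1cc(O)c2c(c1)O[C@@H](c1ccc(OCc3ccccc3)c(OC)c1)[C@@H]2c1cc(OCc2ccccc2)cc(OCc2ccccc2)c1
F3 | step 8 | 4-[(E)-2-{(2R,3R)-2-[4-(benzyloxy)-3-methoxyphenyl]-3-[3,5-bis(benzyloxy)phenyl]-4-hydroxy-2,3-dihydro-1-benzofuran-6-yl}ethenyl]-2-methoxyphenyl acetate | CC(=O)Oc1ccc(/C=C/c2cc(O)c3c(c2)O[C@@H](c2ccc(OCc4ccccc4)c(OC)c2)[C@@H]3c2cc(OCc3ccccc3)cc(OCc3ccccc3)c2)cc1OC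
F4 | step 9 | 4-[(E)-2-{(2R,3R)-2-[4-(benzyloxy)-3-methoxyphenyl]-3-[3,5-bis(benzyloxy)phenyl]-4-(4,4,5,5-tetramethyl-1,3,2-dioxaborolan-2-yl)-2,3-dihydro-1-benzofuran-6-yl}ethenyl]-2-methoxyphenyl acetate | CC(=O)Oc1ccc(/C=C/c2cc(B4OC(C)(C)C(C)(C)O4)c3c(c2)O[C@@H](c2ccc(OCc4ccccc4)c(OC)c2)[C@@H]3c2cc(OCc3ccccc3)cc(OCc3ccccc3)c2)cc1OC
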